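The closed, stirred, isothermal vessel holds substrate, the limiting reagent, and every mole of it must be booked somewhere.

| flask | substrate | remark | time |
|---|---|---|---|
| summer | 0.29 M | the very flask that is asked about, followed so far |  |
| spring | 0.19 M | run made earlier |  |
| flask | 0.29 M |  | 2.0 d |

- summer (time / h: ring / %, substrate / %): 0.833: 9.9, 73.4; 2.00: 16.1, 50.8; 4.00: 16.8, 30.1; 8.00: 13.1, 12.9; 15.0: 4.9, 3.3
- spring (time / h: ring / %, substrate / %): 0.833: 10.2, 77.8; 2.00: 16.3, 57.4; 5.00: 19.1, 29.1; 15.0: 6.8, 5.8; 30.0: 2.0, 0.7

(standard deviation of a reading: 0.5 percentage points)

- the earlier runs were read with a standard deviation of 0.5 percentage points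

1. time, not beyond 2.0 d, at which the flask holds most ring
2. the amount of ring, in percent of the substrate charged, at that time
3. the first time at which ring reaches 12%, in the same percent, in d

The summer run is this flask: a straight line between its first readings takes ring to 12% at 0.0512 d, and its reading of 16.8% at 0.17 d stands above both neighbours.

Entry one is the loss: down to 30.1% of substrate in summer and 29.1% in spring, the apparent first-order rate is 0.300 h⁻¹ and 0.247 h⁻¹, faster at the stronger charge. So write the loss as a[substrate] plus b[substrate] squared. Logarithmic mean concentrations of 0.169 M and 0.109 M then give x, the starting ratio of second-order to first-order loss at this charge, as 1.73.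

Entry two is ring: at the first reading, ring standing per substrate consumed was 37.2% in summer and 45.9% in spring, more in the weaker run, so you book ring to the first-order route. Integrating that route over substrate instead of time gives the ring share, the part of the charge booked through ring over the whole run, whether it stays ring or not: the logarithm of one plus x divided by x, 58.0%. The second-order route takes the remaining 42.0%.

The forecast gave 17.4% at 0.14 d and 12% at 0.046 d, earlier than my line, adding that “the 2 d limit doesn't bind”.

The flask gives 17.5% at 0.147 d and reaches 12% at 0.0501 d.

    2 substrate → open dimer (k = 0.00757 M⁻¹ min⁻¹)
    ring ⇌ isomer of the product (K = 30.0, k = 0.00503 min⁻¹)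
    substrate → ring (k = 0.00250 min⁻¹)

At 2.00 d this flask holds 42.3% as open dimer, each counted as two substrate, and 57.7% as ring and isomer of the product together, beside the booked ring share of 58.0%. The half-life of ring by its forward step to isomer of the product alone, 0.096 d at that time, is shorter than the 2.0 d allowed. Charged with 0.072 M of substrate, a neighbour flask has x scaled down to 0.430 and a ring share of 83.2%; at 2.00 d its ring and isomer of the product together hold 82.9%.

The earlier runs and the new flask are simulated with constants of no real substance; noise was put on by code.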